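# Total synthesis proposal for eupaheliangolide A by fission of a ring-fusion diol

Germacrane numbering is used throughout: ring carbons C1–C10, lactone arm C11 (ring carbon), C12 (carbonyl), C13 (exocyclic CH2), C14 = methyl on C10, C15 = methyl on C4.

## The problem

Eupaheliangolide A (28) is a ten-membered carbocycle in which a C3 ketone is flanked by an E C1=C2 and a Z C4=C5 alkene. A trans α-methylene-γ-butyrolactone is fused across C6/C7, C8 carries a tiglate and C10 a tertiary hydroxyl (6R,7R,8R,10R). C6, C7 and C8 are contiguous, so C7 can control both neighbours if they sit on a small ring. C10 is insulated by C9 and can be related to C8 only through a 1,3-diol relationship. A direct closure of the ten-membered ring pays an entropic price and has to deliver one E and one Z alkene inside a strained ring. The methylene lactone is a Michael acceptor, and the cross-conjugated dienone and the tiglate are base-sensitive. Any C8 carbonyl is β to the C6 lactone oxygen, so it invites E1cB ring opening and C7 epimerisation. The C10 hydroxyl can add across the ring to the C3 carbonyl as long as C1–C2 is saturated. The enabling feature is that C3 and C8 are both oxygenated and stand 1,6 across the ring. A C3–C8 bond turns the macrocycle into a cis-decalin with ring A (C3–C2–C1–C10–C9–C8) and ring B (C3–C4=C5–C6–C7–C8), whose ring-fusion diol can be cut oxidatively. In ring B the C4=C5 alkene is cis of necessity, and ring B has the substitution pattern of carvone.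

## Retrosynthesis

**C1=C2 (28 ⇒ 27).** The E alkene is made last, from a C1 acetoxy group β to the C3 ketone. The alternative of functionalising C2 through a silyl dienol ether and a selenide would need strong base in the presence of the methylene lactone and tiglate. The C1 oxygen, by contrast, arrives together with the C10 hydroxyl and survives Pb(OAc)4. Precursor 27 lacks the dienone. The forward E1cB must give the E isomer.

**C8 ester (27 ⇒ 25 + 26).** The tiglate is attached late, so the unsaturated ester never meets hydride or peracid. Alcohol 25 has one secondary hydroxyl only. The forward step must acylate it beside the tertiary C10 hydroxyl.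

**C8–H (25 ⇒ 23).** C8 is a ketone after the ring fission in any case, so its configuration is best set there. The C10 hydroxyl in 23 is the only handle that can reach it (1,3). The forward reduction must be anti-selective and must leave the C3 enone.

**C3–C8 (23 ⇒ 21), key disconnection.** Reconnecting C3 and C8 as a ditertiary cis-diol gives the 3,8-cyclogermacrane 21. The macrocycle, the Z-enone and the two ketones all result from one cleavage, and C6, C7 and C10 can be set on six-membered rings. The forward step must cut only this diol and must not expose the product to base.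

**C10–O and C1–O (21 ⇒ 20 ⇒ 19 ⇒ 18).** Both oxygens come from the C1=C10 alkene of ring A. Hydride opening of the convex-face epoxide would give the wrong C10 epimer. Water opening at tertiary C10 with inversion gives 10R and leaves a C1 hydroxyl, which is then acetylated. The forward steps need convex-face epoxidation and trans-diaxial opening at C10.

**C1=C10 (18 ⇒ 17).** Ring A is closed by olefin metathesis between a C3 allyl and a C8 methallyl arm. Closing it instead by a sulfonyl carbanion onto a side-chain epoxide would fix C10 on a freely rotating chain without control. Metathesis leaves the alkene to be oxidised on the rigid bicycle. It needs the two arms cis.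

**C2–C3 (17 ⇒ 15 + 16).** The allyl group is added to the ring B ketone of 15. The axial C8 silyloxy group directs it cis to the methallyl arm, which is what the later cis-diol requires. The nucleophile must spare the lactone, hence allylzinc.

**Lactone C12–O (15 ⇒ 12).** The lactone is closed by oxidation of the C6/C12 diol before the C3 addition. The C6 hydroxyl then never needs protection, and the trans-fused lactone locks ring B in the conformation on which steps 7, 9 and 10 rely. The price is the lactone-tolerant reagent in step 7.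

**C6–O (12 ⇒ 9).** The γ-hydroxyl comes from the silyl dienol ether of enone 9. C8 is quaternary, so enolisation can only run towards C6. The oxidant must attack C6, not C4, and anti to the C7 arm.

**C8–C9 (9 ⇒ 6 + 7).** The methallyl group is added by alkylation of the α-silyloxy enolate. Oxygen first and carbon second places C9 trans to the C7 arm. The reverse order would give the C8 epimer, whose axial carbon arm would steer the C3 addition to a trans diol.

**C8–O and C12–O (6 ⇒ 4 ⇒ 2 ⇒ 1).** The C8 oxygen comes from a Rubottom oxidation and the C12 oxygen from allylic chlorination of the isopropenyl group, both while C4=C5 is deactivated as an enone. (S)-Carvone (1) supplies C7, C15 and the C4=C5 alkene.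

## Roads not taken

**Alternative 1:** cut C6–C7. The open-chain bromo ester aldehyde A2 would be treated with CrCl2. The allylchromium formed at C13 adds through C7 to the C6 aldehyde (Nozaki–Hiyama–Kishi type) and gives the ten-membered anti hydroxy ester A1.
- Merits: the closure is convergent and stereoconvergent in the bromide geometry. It sets the anti C6/C7 relationship and delivers the acrylate ready for lactonisation. It is the best-precedented way to close germacranolide rings, and in that respect stronger than the chosen plan.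
- Weak points: it is a true medium-ring closure needing high dilution. The Z-enal of A2 can isomerise. The facial sense relative to C8 rests on 1,2-induction in a floppy chain. C8 and C10 must be made by separate asymmetric steps. A1 still needs lactonisation, two desilylations, C3 oxidation and acylation.
- Against this the chosen plan sets a ring formation without entropic cost, a Z alkene guaranteed by ring B, and C7 from the chiral pool. It pays with a longer linear sequence.

**Alternative 2:** cut C1–C10. Acid A4 would be decarboxylated photocatalytically (4CzIPN, Cs2CO3, blue light). The tertiary α-oxy C10 radical adds to C1 of the β-sulfonyl enone and expels sulfinate to give dienone A3.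
- Merits: the E C1=C2 alkene and the quaternary carbinol form in the ring-closing event under mild, redox-neutral conditions, and the configuration of the acid precursor is irrelevant. The alkene is introduced more directly than in the chosen plan.
- Weak points: a ten-membered radical closure by a tertiary radical competes with reduction and oligomerisation. The 10R outcome depends on the facial preference of a dioxanyl radical inside a forming macrocycle. A4 combines a carboxylate with two Michael acceptors under basic conditions. The methylene must be unmasked later from the silyloxymethyl group.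
- The chosen plan sets against it a ring-forming reaction of an established class and a C10 centre made on a rigid cyclohexane.

**Alternative 3:** cut C7–C8. Bromomethyl butenolide aldehyde A6 would be treated with indium. The allylindium adds through C7 to the C8 aldehyde and gives A5, which lacks only the tiglate.
- Merits: it is the shortest endgame of all. Lactone, methylene, both alkenes and the free C8 hydroxyl appear in one step, with few protecting groups. In step count and convergence it beats the chosen plan.
- Weak points: two stereocentres (C7, C8) are set at once in a macrocyclisation, under control only of C6 and the ring conformation. The allylindium can react at C13 instead of C7. A6 is a β-hydroxy aldehyde (retro-aldol, dehydration) with an acidic, doubly activated C6–H and a sensitive dienone.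
- The chosen plan sets against it stepwise, predictable control: C7 from carvone, C6 and C10 on six-membered rings, C8 by directed reduction.

Key step: step 12

## Route

Remark: 3-chloro-2-methylprop-1-ene (7) is used as its iodide, made by Finkelstein exchange just before use. The hindered tertiary triethylsilyl ether at C8 is assumed to hydrolyse under the aqueous HClO4 of step 10.

Step 1
Reactants: 1 (S)-carvone
Product: 2 (5S)-5-(3-chloroprop-1-en-2-yl)-2-methylcyclohex-2-en-1-one
Conditions: Ca(OCl)2, CO2 (dry ice), CH2Cl2/H2O, 0 °C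
Reagents that add atoms: calcium hypochlorite, [Ca+2].[O-]Cl.[O-]Cl
Why: Ene-type allylic chlorination by hypochlorous acid formed in situ; only the electron-rich isopropenyl alkene reacts, the enone alkene is too electron-poor, and C7 is untouched.

Step 2
Reactants: 2 (5S)-5-(3-chloroprop-1-en-2-yl)-2-methylcyclohex-2-en-1-one
Product: 4 (5S)-5-(3-hydroxyprop-1-en-2-yl)-2-methylcyclohex-2-en-1-one, via allylic acetate 3 (not isolated)
Conditions: KOAc, Bu4NI (cat.), DMF, 60 °C; then K2CO3, MeOH, rt
Reagents that add atoms: potassium acetate, CC(=O)[O-].[K+]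
Why: SN2 displacement of the primary allylic chloride by acetate followed by transesterification with methanol; the weakly basic medium should leave the enone and C7 alone.

Step 3
Reactants: 4 (5S)-5-(3-hydroxyprop-1-en-2-yl)-2-methylcyclohex-2-en-1-one
Product: 6 (5R,6R)-2-methyl-6-(triethylsilyloxy)-5-[3-(triethylsilyloxy)prop-1-en-2-yl]cyclohex-2-en-1-one, via bis(triethylsilyl) dienol ether 5 (not isolated)
Conditions: LiN(iPr)2 (2.2 equiv), THF, −78 °C; Et3SiCl (2.5 equiv), −78 → 0 °C; then mCPBA, NaHCO3, CH2Cl2, −20 °C
Reagents that add atoms: chlorotriethylsilane, CC[Si](Cl)(CC)CC; mCPBA, OOC(=O)c1cccc(Cl)c1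
Why: Kinetic α′-deprotonation and O-silylation of alkoxide and enolate, then Rubottom oxidation of the electron-rich silyl enol ether double bond with silyl transfer to the new oxygen; the oxidant should enter anti to the C7 arm, but this centre is re-formed in step 4, so its purity does not matter.

Step 4
Reactants: 6 (5R,6R)-2-methyl-6-(triethylsilyloxy)-5-[3-(triethylsilyloxy)prop-1-en-2-yl]cyclohex-2-en-1-one; 7 3-chloro-2-methylprop-1-ene
Product: 9 (5R,6S)-2-methyl-6-(2-methylprop-2-en-1-yl)-6-(triethylsilyloxy)-5-[3-(triethylsilyloxy)prop-1-en-2-yl]cyclohex-2-en-1-one, via lithium enolate 8 (not isolated)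
Conditions: LiN(iPr)2, THF, −78 °C; then 3-iodo-2-methylprop-1-ene (from 7, NaI, acetone, rt), −78 → −30 °C
Reagents that add atoms: none
Why: C-alkylation of an α-silyloxy ketone enolate with a reactive allylic iodide; the C7 arm sits pseudo-axial to avoid A(1,2) strain with the C8 silyloxy group, so the electrophile enters anti to it and the new quaternary C8 carries C9 trans and oxygen cis to the arm.

Step 5
Reactants: 9 (5R,6S)-2-methyl-6-(2-methylprop-2-en-1-yl)-6-(triethylsilyloxy)-5-[3-(triethylsilyloxy)prop-1-en-2-yl]cyclohex-2-en-1-one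
Product: 12 (4R,5S,6S)-4-hydroxy-5-(3-hydroxyprop-1-en-2-yl)-2-methyl-6-(2-methylprop-2-en-1-yl)-6-(triethylsilyloxy)cyclohex-2-en-1-one, via trimethylsilyl dienol ether 10 (not isolated), via γ-hydroxy enone 11 (not isolated)
Conditions: Me3SiOTf, Et3N, CH2Cl2, 0 °C; then mCPBA (1.05 equiv), NaHCO3, CH2Cl2, −40 °C; then PPTS, MeOH, 0 °C
Reagents that add atoms: mCPBA, OOC(=O)c1cccc(Cl)c1
Why: Vinylogous Rubottom oxidation: with C8 quaternary the ketone can enolise only towards C6, and the peracid should attack the unhindered diene terminus C6 rather than the methyl-bearing, neopentyl C4, anti to the C7 arm and the C8 silyloxy group, which sets the 6,7-trans relationship; PPTS in methanol then removes the trimethylsilyl and the primary triethylsilyl groups but should spare the hindered tertiary silyl ether.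

Step 6
Reactants: 12 (4R,5S,6S)-4-hydroxy-5-(3-hydroxyprop-1-en-2-yl)-2-methyl-6-(2-methylprop-2-en-1-yl)-6-(triethylsilyloxy)cyclohex-2-en-1-one
Product: 15 (3aS,4S,7aR)-6-methyl-3-methylidene-4-(2-methylprop-2-en-1-yl)-4-(triethylsilyloxy)-3,3a,4,7a-tetrahydro-1-benzofuran-2,5-dione, via hydroxy enal 13 (not isolated), via lactol 14 (not isolated)
Conditions: TEMPO (0.2 equiv), PhI(OAc)2 (2.5 equiv), CH2Cl2, rt
Reagents that add atoms: none
Why: TEMPO-mediated oxidative lactonisation: the primary allylic alcohol is oxidised first, the aldehyde is trapped by the C6 hydroxyl as the trans-fused lactol, and the lactol is oxidised to the methylene lactone; the tertiary C8 oxygen is silylated and cannot compete, and no 1,2-diol is present for PhI(OAc)2 to cleave.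

Step 7
Reactants: 15 (3aS,4S,7aR)-6-methyl-3-methylidene-4-(2-methylprop-2-en-1-yl)-4-(triethylsilyloxy)-3,3a,4,7a-tetrahydro-1-benzofuran-2,5-dione; 16 allyl bromide
Product: 17 (3aS,4S,5R,7aR)-5-hydroxy-6-methyl-3-methylidene-4-(2-methylprop-2-en-1-yl)-5-(prop-2-en-1-yl)-4-(triethylsilyloxy)-3a,4,5,7a-tetrahydro-1-benzofuran-2(3H)-one
Conditions: CH2=CHCH2ZnBr (from 16, Zn, THF, 0 °C, decanted from excess metal), THF, −78 → −20 °C; aq. NH4Cl
Reagents that add atoms: none
Why: 1,2-Allylation of the enone carbonyl through the cyclic transition state of an allylzinc, which at low temperature should spare the lactone and the acrylate unit; the trans-fused lactone locks ring B with the C8 silyloxy group pseudo-axial, so the nucleophile adds anti to it (Felkin–Anh and steric control) and the new C3 centre has allyl cis to the methallyl arm and oxygen cis to the C8 oxygen.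

Step 8
Reactants: 17 (3aS,4S,5R,7aR)-5-hydroxy-6-methyl-3-methylidene-4-(2-methylprop-2-en-1-yl)-5-(prop-2-en-1-yl)-4-(triethylsilyloxy)-3a,4,5,7a-tetrahydro-1-benzofuran-2(3H)-one
Product: 18 (3R,6R,7S,8S)-3-hydroxy-8-(triethylsilyloxy)-3,8-cyclogermacra-1(10),4,11(13)-trien-12,6-olide
Conditions: second-generation Grubbs catalyst (H2IMes)(PCy3)Cl2Ru=CHPh (5 mol %), CH2Cl2, 40 °C
Reagents that add atoms: none
Why: Ring-closing metathesis of the allyl and methallyl arms to a trisubstituted cyclohexene; the arms are cis, so ring A closes cis-fused, and neither the ring alkene nor the acrylate methylene can reach a partner in a ring of reasonable size.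

Step 9
Reactants: 18 (3R,6R,7S,8S)-3-hydroxy-8-(triethylsilyloxy)-3,8-cyclogermacra-1(10),4,11(13)-trien-12,6-olide
Product: 19 (1R,3R,6R,7S,8S,10S)-1,10-epoxy-3-hydroxy-8-(triethylsilyloxy)-3,8-cyclogermacra-4,11(13)-dien-12,6-olide
Conditions: mCPBA (1.1 equiv), NaHCO3, CH2Cl2, 0 °C
Reagents that add atoms: mCPBA, OOC(=O)c1cccc(Cl)c1
Why: Prilezhaev epoxidation of the most electron-rich alkene (C4=C5 is deactivated by two allylic oxygens, the lactone methylene is electron-poor); the peracid should come from the convex face, guided by hydrogen bonding to the axial homoallylic C3 hydroxyl (Henbest effect) and kept off the other face by the axial C8–C7 bond, which sets C1 and C10 with the oxygen on the side of the ring-fusion oxygens.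

Step 10
Reactants: 19 (1R,3R,6R,7S,8S,10S)-1,10-epoxy-3-hydroxy-8-(triethylsilyloxy)-3,8-cyclogermacra-4,11(13)-dien-12,6-olide
Product: 20 (1R,3R,6R,7S,8S,10R)-1,3,8,10-tetrahydroxy-3,8-cyclogermacra-4,11(13)-dien-12,6-olide
Conditions: HClO4 (1 M aq.), THF, 0 °C → rt
Reagents that add atoms: water, O
Why: Acid-catalysed epoxide hydrolysis: in the lactone-locked ring A both the Markovnikov preference and the trans-diaxial (Fürst–Plattner) rule send water to tertiary C10 anti to the epoxide oxygen, so C10 is inverted to 10R while the C1 oxygen stays; the same medium should cleave the tertiary silyl ether.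

Step 11
Reactants: 20 (1R,3R,6R,7S,8S,10R)-1,3,8,10-tetrahydroxy-3,8-cyclogermacra-4,11(13)-dien-12,6-olide
Product: 21 (1R,3R,6R,7S,8S,10R)-1-acetoxy-3,8,10-trihydroxy-3,8-cyclogermacra-4,11(13)-dien-12,6-olide
Conditions: Ac2O (1.2 equiv), pyridine, DMAP (cat.), CH2Cl2, 0 °C
Reagents that add atoms: acetic anhydride, CC(=O)OC(C)=O
Why: Selective acylation of the only secondary hydroxyl beside three tertiary ones; the acetate removes the second 1,2-diol and places the leaving group for step 15.

Step 12
Reactants: 21 (1R,3R,6R,7S,8S,10R)-1-acetoxy-3,8,10-trihydroxy-3,8-cyclogermacra-4,11(13)-dien-12,6-olide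
Product: 23 (1R,4Z,6R,7S,10R)-1-acetoxy-10-hydroxy-3,8-dioxogermacra-4,11(13)-dien-12,6-olide, via cyclic lead diester 22 (not isolated)
Conditions: Pb(OAc)4 (1.1 equiv), CH2Cl2, 0 °C, 20 min; filtered through Celite, concentrated cold and used at once
Reagents that add atoms: none
Why: The cis C3 and C8 hydroxyls displace two acetates on tetravalent lead to give the five-membered cyclic diester 22, which collapses in a concerted two-electron step (Criegee glycol cleavage) to the C3 and C8 ketones, Pb(OAc)2 and AcOH. The closest known reaction type is the Pb(OAc)4 fission of ring-fusion cis-diols of decalins to cyclodecane-1,6-diones. The ten-membered ring is not closed by bond formation; it is released when the bond shared by rings A and B is cut, so no cyclisation mode, dilution or entropic penalty is involved. No stereocentre is created: C1, C6, C7 and C10 keep the configurations set on the bicycle, and C4=C5, cis of necessity in ring B, emerges as the Z-enone. The step needs chemoselectivity for the ring-fusion diol, which the substrate secures: it is the only free 1,2-diol (the neighbour of the C10 hydroxyl is acetylated), it is cis with a gauche O–C–C–O angle that allows the cyclic diester, and both carbinols are tertiary so that only ketones can form. It also needs the product to survive: the new C8 ketone is β to the C6 lactone oxygen and the C3 ketone β to the C1 acetate, so base is excluded, the medium stays weakly acidic and 23 is reduced immediately.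

Step 13
Reactants: 23 (1R,4Z,6R,7S,10R)-1-acetoxy-10-hydroxy-3,8-dioxogermacra-4,11(13)-dien-12,6-olide
Product: 25 (1R,4Z,6R,7R,8R,10R)-1-acetoxy-8,10-dihydroxy-3-oxogermacra-4,11(13)-dien-12,6-olide, via alkoxyborohydride 24 (not isolated)
Conditions: Me4NBH(OAc)3 (5 equiv), MeCN/AcOH (1:1), −30 °C
Reagents that add atoms: none
Why: Evans–Saksena reduction: the C10 hydroxyl exchanges an acetate on boron and delivers hydride to C8 through a chair transition state, which should give the 1,3-anti diol (8R); the reagent does not reduce ketones without a β-hydroxyl, so the C3 enone stays, and the acidic medium protects the C1 acetate and C7.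

Step 14
Reactants: 25 (1R,4Z,6R,7R,8R,10R)-1-acetoxy-8,10-dihydroxy-3-oxogermacra-4,11(13)-dien-12,6-olide; 26 tiglic acid
Product: 27 (1R,4Z,6R,7R,8R,10R)-1-acetoxy-10-hydroxy-3-oxo-8-tigloyloxygermacra-4,11(13)-dien-12,6-olide
Conditions: 26, 2,4,6-Cl3C6H2COCl, Et3N, THF, rt; then 25, DMAP, toluene, 0 °C → rt
Reagents that add atoms: none
Why: Yamaguchi esterification through the mixed anhydride acylates the secondary C8 hydroxyl while the tertiary C10 hydroxyl is too hindered; the E geometry of the tiglate is the stable one, and any β-elimination of the C1 acetate that DMAP begins only anticipates step 15.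

Step 15
Reactants: 27 (1R,4Z,6R,7R,8R,10R)-1-acetoxy-10-hydroxy-3-oxo-8-tigloyloxygermacra-4,11(13)-dien-12,6-olide
Product: 28 eupaheliangolide A
Conditions: DBU (1.2 equiv), CH2Cl2, −20 → 0 °C
Reagents that add atoms: none
Why: E1cB elimination of the β-acetoxy ketone: deprotonation at C2 and loss of acetate from C1 give the enone, and the E isomer should form because the quaternary C10 avoids the position cis to the carbonyl in the eliminating conformer; C10 has no hydrogen, so the alkene can only form towards C2.

## Compound list

1 | (S)-carvone, (5S)-2-methyl-5-(prop-1-en-2-yl)cyclohex-2-en-1-one | CC1=CC[C@@H](CC1=O)C(C)=C | starting material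
2 | (5S)-5-(3-chloroprop-1-en-2-yl)-2-methylcyclohex-2-en-1-one | CC1=CC[C@@H](CC1=O)C(CCl)=C | intermediate
3 | allylic acetate, 2-[(1S)-4-methyl-5-oxocyclohex-3-en-1-yl]prop-2-en-1-yl acetate | CC1=CC[C@@H](CC1=O)C(COC(C)=O)=C | intermediate (not isolated)
4 | (5S)-5-(3-hydroxyprop-1-en-2-yl)-2-methylcyclohex-2-en-1-one | CC1=CC[C@@H](CC1=O)C(CO)=C | intermediate
5 | bis(triethylsilyl) dienol ether, (6S)-3-methyl-2-(triethylsilyloxy)-6-[3-(triethylsilyloxy)prop-1-en-2-yl]cyclohexa-1,3-diene | CC1=CC[C@@H](C=C1O[Si](CC)(CC)CC)C(CO[Si](CC)(CC)CC)=C | intermediate (not isolated)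
6 | (5R,6R)-2-methyl-6-(triethylsilyloxy)-5-[3-(triethylsilyloxy)prop-1-en-2-yl]cyclohex-2-en-1-one (silyloxy trans to the side chain) | CC1=CC[C@@H]([C@@H](O[Si](CC)(CC)CC)C1=O)C(CO[Si](CC)(CC)CC)=C | intermediate
7 | 3-chloro-2-methylprop-1-ene | C=C(C)CCl | starting material
8 | lithium enolate of 6 (C3–OLi, C3=C8) | CC1=CC[C@@H](C(O[Si](CC)(CC)CC)=C1O[Li])C(CO[Si](CC)(CC)CC)=C | intermediate (not isolated)
9 | (5R,6S)-2-methyl-6-(2-methylprop-2-en-1-yl)-6-(triethylsilyloxy)-5-[3-(triethylsilyloxy)prop-1-en-2-yl]cyclohex-2-en-1-one (methallyl trans, silyloxy cis to the side chain) | CC1=CC[C@@H]([C@@](O[Si](CC)(CC)CC)(CC(C)=C)C1=O)C(CO[Si](CC)(CC)CC)=C | intermediate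
10 | trimethylsilyl dienol ether of 9 (C3–OSiMe3, C3=C4 and C5=C6) | CC1=C(O[Si](C)(C)C)[C@](O[Si](CC)(CC)CC)(CC(C)=C)[C@H](C=C1)C(CO[Si](CC)(CC)CC)=C | intermediate (not isolated)
11 | γ-hydroxy enone, (4R,5S,6S)-4-hydroxy-2-methyl-6-(2-methylprop-2-en-1-yl)-6-(triethylsilyloxy)-5-[3-(triethylsilyloxy)prop-1-en-2-yl]cyclohex-2-en-1-one | CC1=C[C@@H](O)[C@@H]([C@@](O[Si](CC)(CC)CC)(CC(C)=C)C1=O)C(CO[Si](CC)(CC)CC)=C | intermediate (not isolated)
12 | (4R,5S,6S)-4-hydroxy-5-(3-hydroxyprop-1-en-2-yl)-2-methyl-6-(2-methylprop-2-en-1-yl)-6-(triethylsilyloxy)cyclohex-2-en-1-one (C6–OH trans to the side chain) | CC1=C[C@@H](O)[C@@H]([C@@](O[Si](CC)(CC)CC)(CC(C)=C)C1=O)C(CO)=C | intermediate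
13 | hydroxy enal, 2-[(1S,2S,6R)-6-hydroxy-4-methyl-2-(2-methylprop-2-en-1-yl)-3-oxo-2-(triethylsilyloxy)cyclohex-4-en-1-yl]prop-2-enal | CC1=C[C@@H](O)[C@@H]([C@@](O[Si](CC)(CC)CC)(CC(C)=C)C1=O)C(C=O)=C | intermediate (not isolated)
14 | lactol, (3aS,4S,7aR)-2-hydroxy-6-methyl-3-methylidene-4-(2-methylprop-2-en-1-yl)-4-(triethylsilyloxy)-3,3a,4,7a-tetrahydro-1-benzofuran-5(2H)-one (either C2 epimer) | C=C1C(O)O[C@@H]2C=C(C)C(=O)[C@](O[Si](CC)(CC)CC)(CC(C)=C)[C@@H]12 | intermediate (not isolated)
15 | (3aS,4S,7aR)-6-methyl-3-methylidene-4-(2-methylprop-2-en-1-yl)-4-(triethylsilyloxy)-3,3a,4,7a-tetrahydro-1-benzofuran-2,5-dione (trans-fused lactone; germacrane 6R,7S,8S) | C=C1C(=O)O[C@@H]2C=C(C)C(=O)[C@](O[Si](CC)(CC)CC)(CC(C)=C)[C@@H]12 | intermediate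
16 | allyl bromide, 3-bromoprop-1-ene | C=CCBr | starting material
17 | (3aS,4S,5R,7aR)-5-hydroxy-6-methyl-3-methylidene-4-(2-methylprop-2-en-1-yl)-5-(prop-2-en-1-yl)-4-(triethylsilyloxy)-3a,4,5,7a-tetrahydro-1-benzofuran-2(3H)-one (allyl cis to methallyl; germacrane 3R,6R,7S,8S) | C=C1C(=O)O[C@@H]2C=C(C)[C@](O)(CC=C)[C@](O[Si](CC)(CC)CC)(CC(C)=C)[C@@H]12 | intermediate
18 | (3R,6R,7S,8S)-3-hydroxy-8-(triethylsilyloxy)-3,8-cyclogermacra-1(10),4,11(13)-trien-12,6-olide (cis-fused octalin, trans lactone) | C=C1C(=O)O[C@@H]2C=C(C)[C@]3(O)CC=C(C)C[C@]3(O[Si](CC)(CC)CC)[C@@H]12 | intermediate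
19 | (1R,3R,6R,7S,8S,10S)-1,10-epoxy-3-hydroxy-8-(triethylsilyloxy)-3,8-cyclogermacra-4,11(13)-dien-12,6-olide (epoxide on the face of the ring-fusion oxygens) | C=C1C(=O)O[C@@H]2C=C(C)[C@]3(O)C[C@H]4O[C@@]4(C)C[C@]3(O[Si](CC)(CC)CC)[C@@H]12 | intermediate
20 | (1R,3R,6R,7S,8S,10R)-1,3,8,10-tetrahydroxy-3,8-cyclogermacra-4,11(13)-dien-12,6-olide (1,10-diol trans, 3,8-diol cis) | C=C1C(=O)O[C@@H]2C=C(C)[C@]3(O)C[C@@H](O)[C@](C)(O)C[C@]3(O)[C@@H]12 | intermediate
21 | (1R,3R,6R,7S,8S,10R)-1-acetoxy-3,8,10-trihydroxy-3,8-cyclogermacra-4,11(13)-dien-12,6-olide | C=C1C(=O)O[C@@H]2C=C(C)[C@]3(O)C[C@@H](OC(C)=O)[C@](C)(O)C[C@]3(O)[C@@H]12 | intermediate (key-step precursor)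
22 | cyclic diacetoxy tetravalent-lead diester of 21 (C3–O–Pb(OAc)2–O–C8) | C=C1C(=O)O[C@@H]2C=C(C)[C@]34C[C@@H](OC(C)=O)[C@](C)(O)C[C@]3(O[Pb](OC(C)=O)(OC(C)=O)O4)[C@@H]12 | intermediate (not isolated)
23 | (1R,4Z,6R,7S,10R)-1-acetoxy-10-hydroxy-3,8-dioxogermacra-4,11(13)-dien-12,6-olide | C=C1C(=O)O[C@@H]2/C=C(/C)C(=O)C[C@@H](OC(C)=O)[C@](C)(O)CC(=O)[C@@H]12 | intermediate (key-step product)
24 | tetramethylammonium diacetoxy(hydrido)borate ester of the C10 hydroxyl of 23 | C=C1C(=O)O[C@@H]2/C=C(/C)C(=O)C[C@@H](OC(C)=O)[C@](C)(O[BH-](OC(C)=O)OC(C)=O)CC(=O)[C@@H]12.C[N+](C)(C)C | intermediate (not isolated)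
25 | (1R,4Z,6R,7R,8R,10R)-1-acetoxy-8,10-dihydroxy-3-oxogermacra-4,11(13)-dien-12,6-olide | C=C1C(=O)O[C@@H]2/C=C(/C)C(=O)C[C@@H](OC(C)=O)[C@](C)(O)C[C@@H](O)[C@@H]12 | intermediate
26 | tiglic acid, (E)-2-methylbut-2-enoic acid | C/C=C(\C)C(=O)O | starting material
27 | (1R,4Z,6R,7R,8R,10R)-1-acetoxy-10-hydroxy-3-oxo-8-tigloyloxygermacra-4,11(13)-dien-12,6-olide | C=C1C(=O)O[C@@H]2/C=C(/C)C(=O)C[C@@H](OC(C)=O)[C@](C)(O)C[C@@H](OC(=O)/C(C)=C/C)[C@@H]12 | intermediate
28 | eupaheliangolide A, (1E,4Z,6R,7R,8R,10R)-10-hydroxy-3-oxo-8-tigloyloxygermacra-1,4,11(13)-trien-12,6-olide | C=C1C(=O)O[C@@H]2/C=C(/C)C(=O)/C=C/[C@](C)(O)C[C@@H](OC(=O)/C(C)=C/C)[C@@H]12 | target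

## Step count and risks

Total: 15 steps. Longest linear sequence: 15 steps from (S)-carvone (1); compounds 7, 16 and 26 enter in steps 4, 7 and 14.

**Step 12 (key step).** The cleavage itself should be fast. The likely failure is decay of 23 during isolation: E1cB loss of the C6 lactone oxygen or epimerisation at C7 next to the new C8 ketone, transannular aldol re-closure, or early loss of the C1 acetate. Fallback: turn the two operations into one reductive fission that never isolates the diketone. Diol 21 is cleaved with Pb(OAc)4 (1.0 equiv) in MeCN/AcOH at −30 °C, and Me4NBH(OAc)3 is added to the same flask once the oxidant is consumed. Ketone 23 is then reduced as it forms, and the route is rejoined at 25 (no new compound, F0).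

**Step 4.** The tetrasubstituted α-silyloxy enolate may react sluggishly at carbon, may suffer O-to-O silyl migration on warming, or may form in competition with γ-deprotonation. Fallback: replace the intermolecular SN2 alkylation by a decarboxylative allylation with zerovalent palladium. Ketone 6 is deprotonated with KN(SiMe3)2 and O-acylated with 2-methylallyl chloroformate to the enol carbonate F1. Pd(PPh3)4 then ionises it, and the ion pair recombines at C8 with loss of CO2, anti to the C7 arm, to give 9.

**Step 5.** The peracid may attack the more electron-rich C3=C4 bond of the dienol ether (α-hydroxylation at C4), or may approach C6 with poor facial selectivity. Fallback: enforce the γ-position by a cycloaddition. Dienol ether 10 (from 9) takes up singlet oxygen (O2, tetraphenylporphyrin, light, −78 °C) across C3 and C6 to give the endoperoxide F2. Reduction with Me2S and loss of the silyl group gives 11, which continues to 12 as in step 5.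

**Step 10.** Water may open the epoxide at C1, or through a free C10 cation without stereospecificity. The acid may also ionise the tertiary allylic C3 hydroxyl or leave the silyl ether in place. Fallback: capture water through a bromonium ion instead of a protonated epoxide and use bromide as the leaving group for the final elimination.
- Alkene 18 with NBS in THF/H2O gives the bromohydrin F3 (bromine on the convex face at C1, hydroxyl anti at C10).
- HF·pyridine removes the silyl group to give the triol F4.
- Pb(OAc)4 gives the bromo diketone F5.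
- Me4NBH(OAc)3 gives the bromo alcohol F6.
- Yamaguchi esterification with 26 gives the bromo tiglate F7.
- Et3N eliminates HBr to 28.

**Step 13.** The C10 hydroxyl may be tied up as a transannular hemiketal with the C3 carbonyl, so that hydride is not delivered intramolecularly and the facial selectivity at C8 is lost or reversed. Reduction at C3 is not expected. Fallback: if the reduction of 23 gives mainly the C8-epimeric alcohol F8, a Mitsunobu esterification with tiglic acid 26 (PPh3, DIAD) inverts C8 and installs the ester in one step, rejoining the route at 27.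

## Further compounds

F0 | step 12 | none | none
F1 | step 4 | 2-methylprop-2-en-1-yl enol carbonate of 6 (C3–O–CO2CH2C(CH3)=CH2, C3=C8) | CC1=CC[C@@H](C(O[Si](CC)(CC)CC)=C1OC(=O)OCC(C)=C)C(CO[Si](CC)(CC)CC)=C
F2 | step 5 | 3,6-endoperoxide of dienol ether 10 (peroxide bridge anti to the C7 arm) | CC1=C[C@H]2OO[C@]1(O[Si](C)(C)C)[C@](O[Si](CC)(CC)CC)(CC(C)=C)[C@H]2C(CO[Si](CC)(CC)CC)=C
F3 | step 10 | bromohydrin, 1-bromo-3,10-dihydroxy-8-(triethylsilyloxy)-3,8-cyclogermacra-4,11(13)-dien-12,6-olide (Br trans to 10-OH) | C=C1C(=O)O[C@@H]2C=C(C)[C@]3(O)C[C@@H](Br)[C@](C)(O)C[C@]3(O[Si](CC)(CC)CC)[C@@H]12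
F4 | step 10 | triol, 1-bromo-3,8,10-trihydroxy-3,8-cyclogermacra-4,11(13)-dien-12,6-olide | C=C1C(=O)O[C@@H]2C=C(C)[C@]3(O)C[C@@H](Br)[C@](C)(O)C[C@]3(O)[C@@H]12
F5 | step 10 | bromo diketone, (4Z)-1-bromo-10-hydroxy-3,8-dioxogermacra-4,11(13)-dien-12,6-olide | C=C1C(=O)O[C@@H]2/C=C(/C)C(=O)C[C@@H](Br)[C@](C)(O)CC(=O)[C@@H]12
F6 | step 10 | bromo alcohol, (4Z)-1-bromo-8,10-dihydroxy-3-oxogermacra-4,11(13)-dien-12,6-olide | C=C1C(=O)O[C@@H]2/C=C(/C)C(=O)C[C@@H](Br)[C@](C)(O)C[C@@H](O)[C@@H]12
F7 | step 10 | bromo tiglate, (4Z)-1-bromo-10-hydroxy-3-oxo-8-tigloyloxygermacra-4,11(13)-dien-12,6-olide | C=C1C(=O)O[C@@H]2/C=C(/C)C(=O)C[C@@H](Br)[C@](C)(O)C[C@@H](OC(=O)/C(C)=C/C)[C@@H]12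
F8 | step 13 | C8-epimeric alcohol, (8S)-epimer of 25 | C=C1C(=O)O[C@@H]2/C=C(/C)C(=O)C[C@@H](OC(C)=O)[C@](C)(O)C[C@H](O)[C@@H]12
A1 | alternative 1 | ten-membered anti hydroxy ester (6R,7S) with 3-O-TBS and 8-O-TES | O[C@@H]1/C=C(/C)[C@H](O[Si](C)(C)C(C)(C)C)/C=C/[C@](C)(O)C[C@@H](O[Si](CC)(CC)CC)[C@H]1C(=C)C(=O)OC
A2 | alternative 1 | open-chain C6 aldehyde with C13 allylic bromide, methyl (Z)-2-(bromomethyl)alk-2-enoate | O=C/C=C(/C)[C@H](O[Si](C)(C)C(C)(C)C)/C=C/[C@](C)(O)C[C@@H](O[Si](CC)(CC)CC)/C=C(\CBr)C(=O)OC
A3 | alternative 2 | ten-membered dienone with 8,10-acetonide and 13-silyloxy lactone (10R) | CC(C)(C)[Si](C)(C)OC[C@@H]1C(=O)O[C@@H]2/C=C(/C)C(=O)/C=C/[C@]3(C)OC(C)(C)O[C@H](C3)[C@@H]12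
A4 | alternative 2 | C10 carboxylic acid (either C10 epimer) with (E)-β-phenylsulfonyl enone | CC(C)(C)[Si](C)(C)OC[C@@H]1C(=O)O[C@H](/C=C(/C)C(=O)/C=C/S(=O)(=O)c2ccccc2)[C@H]1[C@H]1CC(C)(C(=O)O)OC(C)(C)O1
A5 | alternative 3 | 8-O-destigloyl eupaheliangolide A | C=C1C(=O)O[C@@H]2/C=C(/C)C(=O)/C=C/[C@](C)(O)C[C@@H](O)[C@@H]12
A6 | alternative 3 | 3-(bromomethyl)butenolide with C8 aldehyde side chain | BrCC1=C[C@H](OC1=O)/C=C(/C)C(=O)/C=C/[C@](C)(O)CC=O
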